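# Proposed total synthesis of epicatechin 3-O-gallate-(4β→8)-epigallocatechin 3-O-gallate-(4β→8)-catechin 3-O-gallate (CNP0321910.1)

## The problem

The target is a trimer of three 2-arylchroman (flavan) units joined by two C4–C8 bonds, each esterified at O3 with gallic acid. It has eight stereocentres (top unit 2R,3R,4R; middle unit 2R,3R,4S; bottom unit 2R,3S) and twenty-two free phenols. The top and bottom units have the skeletons of (−)-epicatechin and (+)-catechin, so four centres can be bought. The top C4 is set reliably trans to its own C3 oxygen when a nucleophile adds to the C4 cation. The three contiguous centres of ring C of the middle unit lie too far from the outer stereocentres to be relayed from them and need their own source of control. The C4–aryl bonds are benzylic bonds to phloroglucinol-type rings and cleave under acid, the gallates are base-labile, and the free polyphenol oxidises easily, so the phenols must stay masked until a final neutral deprotection; each interflavan bond must also go to C8 and not to C6. The feature that opens a non-classical route is ring C of the middle unit: O1 and C4 sit on the adjacent ring A carbons C8a and C4a, so O1–C8a–C4a–C4 is a latent ortho-quinone methide, while C2–C3 carries the pyrogallol ring and the gallate cis to each other, the pattern of a (Z)-enol ester. Ring C is therefore the formal [4+2] adduct of these two.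

## Retrosynthesis

**Target 24 to perbenzyl ether 23.** The twenty-two phenolic O–CH2Ph bonds are cut last. Benzyl ethers are preferred over methyl ethers or acetates because neutral hydrogenolysis is the only global deprotection that both the gallates and the acid-labile interflavan bonds tolerate. The forward reaction must leave the benzylic C2–O1 and C4–aryl bonds intact.

**23 to diol 22 and acid 15; 22 to bis-silyl ether 21.** The two outer ester C–O bonds are cut next. The outer gallates cannot be carried from the start because the bottom unit passes through an aryllithium, so both outer C3 oxygens are silyl-protected until the skeleton is complete. The middle gallate is not cut here because it arrives with the ring-forming step. The forward steps are a fluoride desilylation and the acylation of one hindered axial and one equatorial secondary alcohol.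

**21 to carbinol 14 and enol gallate 19, through methide 20.** O1–C2 and C3–C4 of the middle ring C are cut together. The conventional cut at the two C4–C8 bonds would need a C4-activated middle unit already carrying its gallate and two successive cation couplings, each with a C8/C6 and an oligomerisation problem. The [4+2] cut removes one ring, three stereocentres and the middle gallate at once. What remains is carbinol 14, in which the top and bottom units meet at one sp3 carbon, and the achiral alkene 19. The forward reaction must deliver the right regiochemistry, transfer the Z geometry into the 2,3-cis pair, place C4 trans to C3 and select one face of 20.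

**14 to aldehyde 7 and bromide 11, through aryllithium 12 and phenoxide 13.** The bond between the carbinol carbon and C8 of the bottom unit is cut. The other aryl–carbinol bond would require metalating a ring next to a free phenol, whereas C8 of benzylated catechin is brominated selectively and lithiated cleanly. Both carbinol epimers serve, so the addition needs no stereocontrol.

**7 to phenol 6; 6 to ether 4 and phenol 5; 4 to 3, 2 and 1.** The formyl C–C bond is cut first, then the C4(top)–C8(middle) bond. Phenol 5 is chosen as the ring A stub over a fully free or fully benzylated triol because its single free hydroxyl does three jobs. It leaves the least hindered ring position for the flavan-4-yl cation, it directs the MgCl2-mediated formylation to its one free ortho position, and it later becomes O1. No late selective benzylation is needed. The cation comes from 4, made from (−)-epicatechin 1 by benzylation (2), silylation (3) and C4 oxidation.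

**19 to alkyne 18 and acid 15; 18 to alcohol 16; 16 to 15.** The vinyl C–O bond is cut to a terminal alkyne and the acid, because [Ru(p-cymene)Cl2]2-catalysed anti-Markovnikov addition gives the Z enol ester directly. Enolate acylation would not control the geometry. Alkyne 18 is a one-carbon homologue of aldehyde 17, which is reached from 15 through 16.

**11 to 10, 9 and (+)-catechin 8.** The C8–Br bond, the silyl ether and the four benzyl ethers are removed in turn. All three forward steps are standard for this flavanol.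

## Roads not taken

**Alternative 1: bottom unit grown on a phloroglucinol stub by epoxide opening.** The cut is O1–C2 of the bottom ring C. In the forward step the free phenol of epoxy-phenol A2 opens the trans-epoxide at the benzylic carbon with inversion (6-endo), giving dimer A1 with the 2,3-trans catechin pattern and a free 3-OH.
- Merits: the middle unit would come intact from the chiral pool with its gallate in place, so its three stereocentres are bought, and phenol–epoxide closures of this kind are established flavan-3-ol chemistry. In stereochemical safety for the middle ring this road is better than the chosen one.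
- Weak points: it builds by asymmetric synthesis the one unit that (+)-catechin 8 supplies ready-made. The electron-rich benzylic epoxide can open by an SN1 path with loss of the trans relationship, or close 5-exo. A1 also still lacks the top unit, which would have to be added by a cation coupling at C8 of a dimer.
- Comparison: the chosen plan uses both cheap flavanols unchanged, has the top unit in place before the ring is formed, and creates three centres, two bonds and the ester in one step.

**Alternative 2: acyloxonium-guided Friedel–Crafts closure of the middle ring C.** The cut is C4–C4a. A Lewis acid ionises either C4 epimer of carbinol A4, the C3 gallate bridges the cation as a dioxolanylium ion, and the 3,5-bis(benzyloxy)phenyl ether ring attacks from the open face to give A3.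
- Merits: it is stereoconvergent at C4, and the 3,4-trans outcome rests on neighbouring-group participation, a firmer basis than the endo preference on which the chosen plan relies. Two of the three gallates are already present.
- Weak points: C2 and C3 must first be made in an open chain as a benzylic aryl ether next to an ester, which costs several steps. That C2–OAr bond, benzylic to a trialkoxyphenyl ring, can itself ionise under the Lewis acid and scramble C2. A3 again has a free C8, so the top unit must be attached afterwards to a dimer carrying two gallates.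
- Comparison: the chosen plan has a shorter, more convergent assembly and forms C2 and C3 in the same step as the ring.

**Alternative 3: aryne cine-etherification from a C8 bromide.** The cut is O1–C8a. LiTMP removes the ring proton ortho to bromine in A6, LiBr is lost to give the C8–C8a aryne, and the tethered C2 alkoxide adds at C8a to give A5.
- Merits: the ring closure touches no stereocentre, so it raises no selectivity question, and the acid-free conditions spare the interflavan bond. In this respect it is superior to the chosen key step.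
- Weak points: all three centres, including the diarylmethine C4, must be set beforehand in an open chain. LiTMP meets many benzyl ethers (α-lithiation and Wittig rearrangement) and an acidic, doubly benzylic C4–H. The C2 alkoxide sits next to the C3 silyl ether and invites silyl migration. All three gallates and the top unit still have to be added to A5.
- Comparison: the chosen plan is far more step-economical and introduces the middle gallate directly.

Key step: step 13

Assumption 1: 3,5-bis(benzyloxy)phenol (5) and 3,4,5-tris(benzyloxy)benzoic acid (15), the benzyl ethers of phloroglucinol and gallic acid, are taken as purchased.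
Assumption 2: the facial preference of the chiral phosphoric acid on methide 20 cannot be predicted with confidence; the enantiomer of the acid that gives the drawn configuration of 21 is chosen by trial.
Assumption 3: carbinol 14 is used as the mixture of its two carbinol epimers, since both give the same methide.

## Route

Step 1
Reactants: 1 (−)-epicatechin
Product: 2 5,7,3',4'-tetra-O-benzyl-(−)-epicatechin (2R,3R; free 3-OH)
Conditions: BnBr (4.4 equiv), K2CO3, DMF, 0 °C → rt
Reagents that add atoms: benzyl bromide, BrCc1ccccc1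
Why: Williamson etherification; carbonate deprotonates only the four phenols, and the mild base at room temperature should leave C2 and the C3 alcohol untouched.

Step 2
Reactants: 2 5,7,3',4'-tetra-O-benzyl-(−)-epicatechin
Product: 3 5,7,3',4'-tetra-O-benzyl-3-O-(tert-butyldimethylsilyl)-(−)-epicatechin
Conditions: TBSCl, imidazole, DMF, rt → 40 °C
Reagents that add atoms: tert-butyldimethylsilyl chloride, CC(C)(C)[Si](C)(C)Cl
Why: Standard silylation of the axial secondary alcohol; the silyl ether withstands the later Lewis acid, magnesium phenoxide and organolithium steps.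

Step 3
Reactants: 3 5,7,3',4'-tetra-O-benzyl-3-O-TBS-(−)-epicatechin
Product: 4 4β-(2-ethoxyethoxy)-5,7,3',4'-tetra-O-benzyl-3-O-TBS-epicatechin (C4 ether trans to the C3 silyloxy group)
Conditions: DDQ (2 equiv), 2-ethoxyethanol (5 equiv), CH2Cl2, rt
Reagents that add atoms: 2-ethoxyethanol, CCOCCO
Why: DDQ benzylic oxidation; hydride abstraction from C4 gives a cation stabilised by the 5,7-dialkoxy ring A, and the alcohol adds anti to the C3 substituent. The C4 configuration is not critical because the centre is ionised again in step 4.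

Step 4
Reactants: 4 4β-(2-ethoxyethoxy) ether of the top unit, 5 3,5-bis(benzyloxy)phenol (3 equiv)
Product: 6 2-[5,7,3',4'-tetra-O-benzyl-3-O-TBS-epicatechin-4β-yl]-3,5-bis(benzyloxy)phenol (new aryl group trans to C3–OTBS; phenol OH ortho to the new C–C bond)
Conditions: TMSOTf (0.2 equiv), CH2Cl2, −78 → −40 °C
Reagents that add atoms: none
Why: Friedel–Crafts alkylation by the flavan-4-yl cation; attack anti to the axial C3 silyloxy group sets the 4β (3,4-trans) centre. The two equivalent positions between OH and OBn are less hindered than the one between two OBn groups, the same bias that sends such cations to C8 rather than C6 of benzylated flavans, and the excess of 5 suppresses double alkylation and self-condensation of 4.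

Step 5
Reactants: 6 top-unit phenol
Product: 7 2-hydroxy-4,6-bis(benzyloxy)-3-[5,7,3',4'-tetra-O-benzyl-3-O-TBS-epicatechin-4β-yl]benzaldehyde
Conditions: MgCl2 (3 equiv), Et3N (6 equiv), (CH2O)n (8 equiv), THF, reflux
Reagents that add atoms: paraformaldehyde (as formaldehyde), C=O
Why: Casnati–Skattebøl ortho-formylation; the magnesium phenoxide delivers formaldehyde only to the single free ortho position and a second formaldehyde oxidises the hydroxymethyl group, so the para position between the benzyloxy groups is untouched. The non-acidic medium spares the C4–aryl bond and the silyl ether.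

Step 6
Reactants: 8 (+)-catechin
Product: 9 5,7,3',4'-tetra-O-benzyl-(+)-catechin (2R,3S; free 3-OH)
Conditions: BnBr (4.4 equiv), K2CO3, DMF, 0 °C → rt
Reagents that add atoms: benzyl bromide, BrCc1ccccc1
Why: Williamson etherification of the four phenols, as in step 1.

Step 7
Reactants: 9 5,7,3',4'-tetra-O-benzyl-(+)-catechin
Product: 10 5,7,3',4'-tetra-O-benzyl-3-O-(tert-butyldimethylsilyl)-(+)-catechin
Conditions: TBSCl, imidazole, DMF, rt
Reagents that add atoms: tert-butyldimethylsilyl chloride, CC(C)(C)[Si](C)(C)Cl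
Why: Standard silylation of the equatorial secondary alcohol; the base-stable mask is needed for the lithiation.

Step 8
Reactants: 10 5,7,3',4'-tetra-O-benzyl-3-O-TBS-(+)-catechin
Product: 11 8-bromo-5,7,3',4'-tetra-O-benzyl-3-O-TBS-(+)-catechin
Conditions: NBS (1.05 equiv), CH2Cl2, −78 °C → rt
Reagents that add atoms: N-bromosuccinimide, O=C1CCC(=O)N1Br
Why: Electrophilic aromatic bromination; C8, flanked by the ring oxygen and one benzyloxy group, is more accessible than C6 between two benzyloxy groups, and the catechol ring is less activated.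

Step 9
Reactants: 11 8-bromo bottom unit (1.3 equiv), 7 top-unit salicylaldehyde
Product: 14 ortho-hydroxy diarylcarbinol joining C8 of the bottom unit to the ring A stub of the top unit (both epimers at the carbinol carbon), via 8-lithio flavan 12 (not isolated), via sodium phenoxide 13 (not isolated)
Conditions: 11, t-BuLi (2 equiv per 11), THF, −78 °C; separately 7, NaH (1.05 equiv), THF, 0 °C; combine at −78 → −20 °C; then H2O
Reagents that add atoms: none
Why: Bromine–lithium exchange followed by 1,2-addition of the aryllithium to the aldehyde; deprotonating the phenol first with a sacrificial base is the usual way to add organometallics to salicylaldehydes without wasting the nucleophile. The new carbinol centre forms unselectively, which is harmless because it is ionised in step 13.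

Step 10
Reactants: 15 3,4,5-tris(benzyloxy)benzoic acid
Product: 16 3,4,5-tris(benzyloxy)benzyl alcohol
Conditions: LiAlH4, THF, 0 °C → reflux
Reagents that add atoms: none
Why: Hydride reduction of a carboxylic acid to the primary alcohol; benzyl ethers are inert.

Step 11
Reactants: 16 3,4,5-tris(benzyloxy)benzyl alcohol
Product: 18 5-ethynyl-1,2,3-tris(benzyloxy)benzene, via 3,4,5-tris(benzyloxy)benzaldehyde 17 (not isolated)
Conditions: MnO2 (10 equiv), THF, rt; then Ohira–Bestmann reagent, K2CO3, MeOH, rt
Reagents that add atoms: dimethyl (1-diazo-2-oxopropyl)phosphonate, CC(=O)C(=[N+]=[N-])P(=O)(OC)OC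
Why: Benzylic oxidation with MnO2 followed in the same flask by Ohira–Bestmann (Seyferth–Gilbert) homologation of the non-enolisable aldehyde to the terminal alkyne.

Step 12
Reactants: 18 5-ethynyl-1,2,3-tris(benzyloxy)benzene, 15 3,4,5-tris(benzyloxy)benzoic acid
Product: 19 (Z)-2-[3,4,5-tris(benzyloxy)phenyl]ethenyl 3,4,5-tris(benzyloxy)benzoate
Conditions: [Ru(p-cymene)Cl2]2 (2 mol%), P(4-ClC6H4)3 (6 mol%), DMAP (8 mol%), toluene, 60 °C
Reagents that add atoms: none
Why: [Ru(p-cymene)Cl2]2-catalysed anti-Markovnikov hydro-acyloxylation of a terminal alkyne; the carboxylate adds to the terminal carbon of a ruthenium vinylidene and protonation gives the Z enol ester.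

Step 13
Reactants: 14 ortho-hydroxy diarylcarbinol (both epimers), 19 (Z)-enol gallate (2 equiv)
Product: 21 silyl-protected trimer bearing the middle gallate (middle ring C 2,3-cis-3,4-trans; outer C3 oxygens as TBS ethers), via ortho-quinone methide 20 (not isolated)
Conditions: TRIP [3,3'-bis(2,4,6-triisopropylphenyl)-1,1'-binaphthyl-2,2'-diyl hydrogen phosphate] (10 mol%, the enantiomer that gives the 2R,3R,4S middle ring), 5 Å MS, toluene, −20 °C → rt
Reagents that add atoms: none
Why: Proposed new method: the chiral phosphoric acid ionises either epimer of 14 with loss of water to the hydrogen-bonded ortho-quinone methide 20, whose O1=C8a–C4a=C4 heterodiene adds the alkene of 19 in an inverse-electron-demand [4+2] cycloaddition in which C3–C4 forms ahead of O1–C2. The closest known reaction type is the Brønsted-acid-catalysed [4+2] cycloaddition of ortho-quinone methides, generated in situ from ortho-hydroxybenzhydryl alcohols, with styrenes, enamides and enol ethers; a 2-arylvinyl ester has not served as the 2π partner. Ring C of the middle unit closes as a six-membered pyran by bonding at both diene termini (asynchronous concerted [4+2]; in the stepwise limit, conjugate addition at C4 followed by capture of the C2 benzylic cation by the phenol oxygen). The regiochemistry should follow from the polarisation of 19: the acylated oxygen is a weak donor, so positive charge is better carried at the benzylic carbon, the ester-bearing carbon attacks the methide carbon and the benzylic carbon is taken by O1. C2 and C3 come out cis because both bonds form on the same face of the Z alkene. C4 is set trans to the C3 gallate by endo approach of the alkene to the Z-configured methide, in which allylic strain with the peri C5 benzyloxy group turns the C4 aryl group toward the carbonyl oxygen. The absolute sense (2R,3R,4S in the middle ring of the target) depends on which face of 20 is attacked and is meant to be set by the confined chiral phosphate bound to the methide oxygen, acting with or against the two flanking flavan units. Toluene and low temperature are chosen to keep the ion pair tight and to suppress a free benzylic cation that could lose the Z geometry by rotation or acyloxonium formation.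

Step 14
Reactants: 21 silyl-protected trimer
Product: 22 trimer diol (free 3-OH on the top and bottom units; middle gallate and sixteen benzyl ethers retained)
Conditions: HF·pyridine, pyridine, THF, 0 °C → rt
Reagents that add atoms: none
Why: Fluoride-mediated Si–O cleavage; the buffered medium generates no alkoxide next to the aryl ester and is too weakly acidic to ionise the C4–aryl bonds.

Step 15
Reactants: 22 trimer diol, 15 3,4,5-tris(benzyloxy)benzoic acid (4 equiv)
Product: 23 docosa-O-benzyl ether of the target (all three C3 oxygens as tri-O-benzylgallates)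
Conditions: DCC (4 equiv), DMAP, CH2Cl2, rt
Reagents that add atoms: none
Why: Steglich esterification; the acylpyridinium from DMAP is reactive enough for the hindered axial 3-OH of the top unit, and no stereocentre is touched.

Step 16
Reactants: 23 docosa-O-benzyl ether of the target
Product: 24 epicatechin 3-O-gallate-(4β→8)-epigallocatechin 3-O-gallate-(4β→8)-catechin 3-O-gallate (target)
Conditions: H2 (1 atm), Pd(OH)2/C, THF/MeOH/H2O, rt
Reagents that add atoms: none
Why: Catalytic hydrogenolysis of the twenty-two benzyl ethers under neutral conditions; esters, the benzylic C2–O1 bonds and the C4–aryl bonds are stable to these mild conditions.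

## Compound list

1 | (−)-epicatechin | O[C@@H]1Cc2c(O)cc(O)cc2O[C@@H]1c1ccc(O)c(O)c1 | starting material
2 | 5,7,3',4'-tetra-O-benzyl-(−)-epicatechin | O[C@@H]1Cc2c(OCc9ccccc9)cc(OCc9ccccc9)cc2O[C@@H]1c1ccc(OCc9ccccc9)c(OCc9ccccc9)c1 | intermediate
3 | 5,7,3',4'-tetra-O-benzyl-3-O-TBS-(−)-epicatechin | CC(C)(C)[Si](C)(C)O[C@@H]1Cc2c(OCc9ccccc9)cc(OCc9ccccc9)cc2O[C@@H]1c1ccc(OCc9ccccc9)c(OCc9ccccc9)c1 | intermediate
4 | 4β-(2-ethoxyethoxy)-5,7,3',4'-tetra-O-benzyl-3-O-TBS-epicatechin (C4 ether trans to C3–OTBS) | CCOCCO[C@H]1c2c(OCc9ccccc9)cc(OCc9ccccc9)cc2O[C@H](c2ccc(OCc9ccccc9)c(OCc9ccccc9)c2)[C@@H]1O[Si](C)(C)C(C)(C)C | intermediate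
5 | 3,5-bis(benzyloxy)phenol | Oc1cc(OCc9ccccc9)cc(OCc9ccccc9)c1 | starting material
6 | 2-[5,7,3',4'-tetra-O-benzyl-3-O-TBS-epicatechin-4β-yl]-3,5-bis(benzyloxy)phenol | Oc1cc(OCc9ccccc9)cc(OCc9ccccc9)c1[C@H]2c3c(OCc9ccccc9)cc(OCc9ccccc9)cc3O[C@H](c3ccc(OCc9ccccc9)c(OCc9ccccc9)c3)[C@@H]2O[Si](C)(C)C(C)(C)C | intermediate
7 | 2-hydroxy-4,6-bis(benzyloxy)-3-[5,7,3',4'-tetra-O-benzyl-3-O-TBS-epicatechin-4β-yl]benzaldehyde | O=Cc1c(O)c([C@H]2c3c(OCc9ccccc9)cc(OCc9ccccc9)cc3O[C@H](c3ccc(OCc9ccccc9)c(OCc9ccccc9)c3)[C@@H]2O[Si](C)(C)C(C)(C)C)c(OCc9ccccc9)cc1OCc9ccccc9 | intermediate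
8 | (+)-catechin | O[C@H]1Cc2c(O)cc(O)cc2O[C@@H]1c1ccc(O)c(O)c1 | starting material
9 | 5,7,3',4'-tetra-O-benzyl-(+)-catechin | O[C@H]1Cc2c(OCc9ccccc9)cc(OCc9ccccc9)cc2O[C@@H]1c1ccc(OCc9ccccc9)c(OCc9ccccc9)c1 | intermediate
10 | 5,7,3',4'-tetra-O-benzyl-3-O-TBS-(+)-catechin | CC(C)(C)[Si](C)(C)O[C@H]1Cc2c(OCc9ccccc9)cc(OCc9ccccc9)cc2O[C@@H]1c1ccc(OCc9ccccc9)c(OCc9ccccc9)c1 | intermediate
11 | 8-bromo-5,7,3',4'-tetra-O-benzyl-3-O-TBS-(+)-catechin | CC(C)(C)[Si](C)(C)O[C@H]1Cc2c(OCc9ccccc9)cc(OCc9ccccc9)c(Br)c2O[C@@H]1c1ccc(OCc9ccccc9)c(OCc9ccccc9)c1 | intermediate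
12 | 8-lithio-5,7,3',4'-tetra-O-benzyl-3-O-TBS-(+)-catechin | CC(C)(C)[Si](C)(C)O[C@H]1Cc2c(OCc9ccccc9)cc(OCc9ccccc9)c([Li])c2O[C@@H]1c1ccc(OCc9ccccc9)c(OCc9ccccc9)c1 | intermediate (not isolated)
13 | sodium phenoxide of aldehyde 7 | [Na+].[O-]c1c(C=O)c(OCc9ccccc9)cc(OCc9ccccc9)c1[C@H]2c3c(OCc9ccccc9)cc(OCc9ccccc9)cc3O[C@H](c3ccc(OCc9ccccc9)c(OCc9ccccc9)c3)[C@@H]2O[Si](C)(C)C(C)(C)C | intermediate (not isolated)
14 | {2-hydroxy-4,6-bis(benzyloxy)-3-[tetra-O-benzyl-3-O-TBS-epicatechin-4β-yl]phenyl}[tetra-O-benzyl-3-O-TBS-catechin-8-yl]methanol, both carbinol epimers | OC(c1c(OCc9ccccc9)cc(OCc9ccccc9)c2c1O[C@H](c1ccc(OCc9ccccc9)c(OCc9ccccc9)c1)[C@@H](O[Si](C)(C)C(C)(C)C)C2)c1c(OCc9ccccc9)cc(OCc9ccccc9)c([C@H]2c3c(OCc9ccccc9)cc(OCc9ccccc9)cc3O[C@H](c3ccc(OCc9ccccc9)c(OCc9ccccc9)c3)[C@@H]2O[Si](C)(C)C(C)(C)C)c1O | intermediate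
15 | 3,4,5-tris(benzyloxy)benzoic acid | OC(=O)c1cc(OCc9ccccc9)c(OCc9ccccc9)c(OCc9ccccc9)c1 | starting material
16 | 3,4,5-tris(benzyloxy)benzyl alcohol | OCc1cc(OCc9ccccc9)c(OCc9ccccc9)c(OCc9ccccc9)c1 | intermediate
17 | 3,4,5-tris(benzyloxy)benzaldehyde | O=Cc1cc(OCc9ccccc9)c(OCc9ccccc9)c(OCc9ccccc9)c1 | intermediate (not isolated)
18 | 5-ethynyl-1,2,3-tris(benzyloxy)benzene | C#Cc1cc(OCc9ccccc9)c(OCc9ccccc9)c(OCc9ccccc9)c1 | intermediate
19 | (Z)-2-[3,4,5-tris(benzyloxy)phenyl]ethenyl 3,4,5-tris(benzyloxy)benzoate | O=C(O/C=C\c1cc(OCc9ccccc9)c(OCc9ccccc9)c(OCc9ccccc9)c1)c1cc(OCc9ccccc9)c(OCc9ccccc9)c(OCc9ccccc9)c1 | intermediate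
20 | (Z)-ortho-quinone methide: 3,5-bis(benzyloxy)-6-[(tetra-O-benzyl-3-O-TBS-catechin-8-yl)methylidene]-2-[tetra-O-benzyl-3-O-TBS-epicatechin-4β-yl]cyclohexa-2,4-dien-1-one, aryl group syn to the carbonyl | O=C1C([C@H]2c3c(OCc9ccccc9)cc(OCc9ccccc9)cc3O[C@H](c3ccc(OCc9ccccc9)c(OCc9ccccc9)c3)[C@@H]2O[Si](C)(C)C(C)(C)C)=C(OCc9ccccc9)C=C(OCc9ccccc9)/C1=C/c1c(OCc9ccccc9)cc(OCc9ccccc9)c2c1O[C@H](c1ccc(OCc9ccccc9)c(OCc9ccccc9)c1)[C@@H](O[Si](C)(C)C(C)(C)C)C2 | intermediate (not isolated)
21 | protected trimer: [tetra-O-benzyl-3-O-TBS-epicatechin]-(4β→8)-[penta-O-benzyl-epigallocatechin 3-O-(tri-O-benzylgallate)]-(4β→8)-[tetra-O-benzyl-3-O-TBS-catechin] | O=C(O[C@@H]1[C@@H](c2c(OCc9ccccc9)cc(OCc9ccccc9)c3c2O[C@H](c2ccc(OCc9ccccc9)c(OCc9ccccc9)c2)[C@@H](O[Si](C)(C)C(C)(C)C)C3)c2c(OCc9ccccc9)cc(OCc9ccccc9)c([C@H]3c4c(OCc9ccccc9)cc(OCc9ccccc9)cc4O[C@H](c4ccc(OCc9ccccc9)c(OCc9ccccc9)c4)[C@@H]3O[Si](C)(C)C(C)(C)C)c2O[C@@H]1c1cc(OCc9ccccc9)c(OCc9ccccc9)c(OCc9ccccc9)c1)c1cc(OCc9ccccc9)c(OCc9ccccc9)c(OCc9ccccc9)c1 | intermediate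
22 | trimer diol: as 21 with free 3-OH on the top and bottom units | O=C(O[C@@H]1[C@@H](c2c(OCc9ccccc9)cc(OCc9ccccc9)c3c2O[C@H](c2ccc(OCc9ccccc9)c(OCc9ccccc9)c2)[C@@H](O)C3)c2c(OCc9ccccc9)cc(OCc9ccccc9)c([C@H]3c4c(OCc9ccccc9)cc(OCc9ccccc9)cc4O[C@H](c4ccc(OCc9ccccc9)c(OCc9ccccc9)c4)[C@@H]3O)c2O[C@@H]1c1cc(OCc9ccccc9)c(OCc9ccccc9)c(OCc9ccccc9)c1)c1cc(OCc9ccccc9)c(OCc9ccccc9)c(OCc9ccccc9)c1 | intermediate
23 | docosa-O-benzyl ether of the target (three tri-O-benzylgallates) | O=C(O[C@@H]1[C@@H](c2c(OCc9ccccc9)cc(OCc9ccccc9)c3c2O[C@H](c2ccc(OCc9ccccc9)c(OCc9ccccc9)c2)[C@@H](OC(=O)c2cc(OCc9ccccc9)c(OCc9ccccc9)c(OCc9ccccc9)c2)C3)c2c(OCc9ccccc9)cc(OCc9ccccc9)c([C@H]3c4c(OCc9ccccc9)cc(OCc9ccccc9)cc4O[C@H](c4ccc(OCc9ccccc9)c(OCc9ccccc9)c4)[C@@H]3OC(=O)c3cc(OCc9ccccc9)c(OCc9ccccc9)c(OCc9ccccc9)c3)c2O[C@@H]1c1cc(OCc9ccccc9)c(OCc9ccccc9)c(OCc9ccccc9)c1)c1cc(OCc9ccccc9)c(OCc9ccccc9)c(OCc9ccccc9)c1 | intermediate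
24 | epicatechin 3-O-gallate-(4β→8)-epigallocatechin 3-O-gallate-(4β→8)-catechin 3-O-gallate | O=C(O[C@@H]1[C@@H](c2c(O)cc(O)c3c2O[C@H](c2ccc(O)c(O)c2)[C@@H](OC(=O)c2cc(O)c(O)c(O)c2)C3)c2c(O)cc(O)c([C@H]3c4c(O)cc(O)cc4O[C@H](c4ccc(O)c(O)c4)[C@@H]3OC(=O)c3cc(O)c(O)c(O)c3)c2O[C@@H]1c1cc(O)c(O)c(O)c1)c1cc(O)c(O)c(O)c1 | target

## Step count and risks

Total: 16 steps. Longest linear sequence: 10 steps (steps 1–5, 9, 13–16, from (−)-epicatechin).

**Step 13 (key step, Proposed new method).**
- Low reactivity: the methide carbon is stabilised by two trioxygenated aryl rings and may be too weak an electrophile for the moderately nucleophilic alkene.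
- Reversed regiochemistry: the ester oxygen could still direct bond formation through the aryl-bearing carbon.
- Loss of alkene geometry: a fully stepwise cationic path, with rotation or acyloxonium formation, would erode the 2,3-cis relationship.
- Poor endo/exo or facial selectivity: the methide oxygen is shielded by the top unit, and the catalyst may be mismatched with the two chiral flanks.
- Cleavage of the C4–C8 bond: prolonged acid exposure could break the top interflavan bond.

Fallback with known chemistry: the middle ring is taken from the chiral pool and joined by the established flavan-4-yl cation couplings. Commercial (−)-epigallocatechin gallate is perbenzylated (BnBr, K2CO3, DMF) to octa-O-benzyl-epigallocatechin gallate F1. F1 is oxidised with DDQ and 2-ethoxyethanol to its 4β-(2-ethoxyethoxy) ether F2. F2 is condensed with an excess of nucleophile 10 (TMSOTf, CH2Cl2, −78 °C), the C3 gallate shielding the α face, to give the 4β→8 dimer F3. F3 then serves as the nucleophile toward the cation from 4 (TMSOTf, CH2Cl2, −78 °C) at C8 of its upper unit. This fallback sets out from 4 and 10 and returns to the route at 21.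

**Step 4.** The cation may attack para to the hydroxyl (between the two benzyloxy groups) or alkylate the product a second time, giving regioisomeric or doubly alkylated stubs. Fallback: 4 is condensed with an excess of phloroglucinol (TMSOTf, THF/CH2Cl2), a threefold-symmetric nucleophile that can give only one C-adduct, the 4β-(2,4,6-trihydroxyphenyl)flavan F4. MgCl2-mediated ortho-formylation (MgCl2, Et3N, (CH2O)n) at either of its two equivalent ring positions gives the trihydroxybenzaldehyde F5. Two equivalents of BnBr with K2CO3 should then alkylate the hydroxyl para to the aldehyde and the unhindered ortho hydroxyl, leaving the chelated hydroxyl next to the flavanyl group free. This fallback sets out from 4 and returns at 7.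

**Step 9.** The phenoxide deactivates the already hindered aldehyde, so addition may stall and the aryllithium may be protonated instead. The doubly activated carbinol may also ionise during isolation; it would be purified on triethylamine-deactivated silica or used crude. Fallback: the phenol of 7 is masked as its allyl ether F6 (allyl bromide, K2CO3, DMF). Aryllithium 12 is added to the now neutral aldehyde to give the allyl-protected carbinol F7. The allyl group is removed under neutral conditions with Pd(PPh3)4 (zerovalent palladium) and morpholine. This fallback sets out from 7 and returns at 14.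

**Step 12.** Competing Markovnikov addition, Z-to-E isomerisation of the product on the metal, or alkyne dimerisation may lower the geometric purity that step 13 depends on. Fallback: alkyne 18 is converted by [Rh(cod)Cl]2-catalysed trans-hydroboration (P(i-Pr)3, Et3N, pinacolborane) into the (Z)-alkenyl pinacol boronate F8. F8 is treated with KHF2 to give the potassium (Z)-alkenyltrifluoroborate F9. F9 is coupled with acid 15 by Cu(OAc)2-promoted oxidative C–O coupling of the Chan–Lam type (DMAP, 4 Å MS, air) with retention of alkene geometry. This fallback sets out from 18 and returns at 19.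

## Further compounds

F1 | step 13 | octa-O-benzyl-(−)-epigallocatechin gallate | O=C(O[C@@H]1Cc2c(OCc9ccccc9)cc(OCc9ccccc9)cc2O[C@@H]1c1cc(OCc9ccccc9)c(OCc9ccccc9)c(OCc9ccccc9)c1)c1cc(OCc9ccccc9)c(OCc9ccccc9)c(OCc9ccccc9)c1
F2 | step 13 | 4β-(2-ethoxyethoxy)-octa-O-benzyl-epigallocatechin gallate (C4 ether trans to the C3 ester) | O=C(O[C@@H]1[C@@H](OCCOCC)c2c(OCc9ccccc9)cc(OCc9ccccc9)cc2O[C@@H]1c1cc(OCc9ccccc9)c(OCc9ccccc9)c(OCc9ccccc9)c1)c1cc(OCc9ccccc9)c(OCc9ccccc9)c(OCc9ccccc9)c1
F3 | step 13 | [octa-O-benzyl-epigallocatechin gallate]-(4β→8)-[tetra-O-benzyl-3-O-TBS-catechin] | O=C(O[C@@H]1[C@@H](c2c(OCc9ccccc9)cc(OCc9ccccc9)c3c2O[C@H](c2ccc(OCc9ccccc9)c(OCc9ccccc9)c2)[C@@H](O[Si](C)(C)C(C)(C)C)C3)c2c(OCc9ccccc9)cc(OCc9ccccc9)cc2O[C@@H]1c1cc(OCc9ccccc9)c(OCc9ccccc9)c(OCc9ccccc9)c1)c1cc(OCc9ccccc9)c(OCc9ccccc9)c(OCc9ccccc9)c1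
F4 | step 4 | 2-[tetra-O-benzyl-3-O-TBS-epicatechin-4β-yl]benzene-1,3,5-triol | Oc1cc(O)c([C@H]2c3c(OCc9ccccc9)cc(OCc9ccccc9)cc3O[C@H](c3ccc(OCc9ccccc9)c(OCc9ccccc9)c3)[C@@H]2O[Si](C)(C)C(C)(C)C)c(O)c1
F5 | step 4 | 2,4,6-trihydroxy-3-[tetra-O-benzyl-3-O-TBS-epicatechin-4β-yl]benzaldehyde | O=Cc1c(O)cc(O)c([C@H]2c3c(OCc9ccccc9)cc(OCc9ccccc9)cc3O[C@H](c3ccc(OCc9ccccc9)c(OCc9ccccc9)c3)[C@@H]2O[Si](C)(C)C(C)(C)C)c1O
F6 | step 9 | 2-(allyloxy)-4,6-bis(benzyloxy)-3-[tetra-O-benzyl-3-O-TBS-epicatechin-4β-yl]benzaldehyde | O=Cc1c(OCC=C)c([C@H]2c3c(OCc9ccccc9)cc(OCc9ccccc9)cc3O[C@H](c3ccc(OCc9ccccc9)c(OCc9ccccc9)c3)[C@@H]2O[Si](C)(C)C(C)(C)C)c(OCc9ccccc9)cc1OCc9ccccc9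
F7 | step 9 | O-allyl ether of carbinol 14 (phenol oxygen allylated, both carbinol epimers) | OC(c1c(OCc9ccccc9)cc(OCc9ccccc9)c2c1O[C@H](c1ccc(OCc9ccccc9)c(OCc9ccccc9)c1)[C@@H](O[Si](C)(C)C(C)(C)C)C2)c1c(OCc9ccccc9)cc(OCc9ccccc9)c([C@H]2c3c(OCc9ccccc9)cc(OCc9ccccc9)cc3O[C@H](c3ccc(OCc9ccccc9)c(OCc9ccccc9)c3)[C@@H]2O[Si](C)(C)C(C)(C)C)c1OCC=C
F8 | step 12 | (Z)-2-[3,4,5-tris(benzyloxy)phenyl]ethenylboronic acid pinacol ester | CC1(C)OB(/C=C\c2cc(OCc9ccccc9)c(OCc9ccccc9)c(OCc9ccccc9)c2)OC1(C)C
F9 | step 12 | potassium (Z)-2-[3,4,5-tris(benzyloxy)phenyl]ethenyltrifluoroborate | [K+].F[B-](F)(F)/C=C\c1cc(OCc9ccccc9)c(OCc9ccccc9)c(OCc9ccccc9)c1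
A1 | alternative 1 | [octa-O-benzyl-epigallocatechin gallate]-(4β→8)-[tetra-O-benzyl-catechin] with free 3-OH on the bottom unit | O=C(O[C@@H]1[C@@H](c2c(OCc9ccccc9)cc(OCc9ccccc9)c3c2O[C@H](c2ccc(OCc9ccccc9)c(OCc9ccccc9)c2)[C@@H](O)C3)c2c(OCc9ccccc9)cc(OCc9ccccc9)cc2O[C@@H]1c1cc(OCc9ccccc9)c(OCc9ccccc9)c(OCc9ccccc9)c1)c1cc(OCc9ccccc9)c(OCc9ccccc9)c(OCc9ccccc9)c1
A2 | alternative 1 | octa-O-benzyl-epigallocatechin gallate carrying at C4β a 2-hydroxy-4,6-bis(benzyloxy)phenyl group whose 3-position bears a (2S,3S)-trans-3-[3,4-bis(benzyloxy)phenyl]oxiran-2-ylmethyl chain | O=C(O[C@@H]1[C@@H](c2c(O)c(C[C@@H]3O[C@H]3c3ccc(OCc9ccccc9)c(OCc9ccccc9)c3)c(OCc9ccccc9)cc2OCc9ccccc9)c2c(OCc9ccccc9)cc(OCc9ccccc9)cc2O[C@@H]1c1cc(OCc9ccccc9)c(OCc9ccccc9)c(OCc9ccccc9)c1)c1cc(OCc9ccccc9)c(OCc9ccccc9)c(OCc9ccccc9)c1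
A3 | alternative 2 | perbenzylated epigallocatechin gallate-(4β→8)-catechin gallate dimer | O=C(O[C@@H]1[C@@H](c2c(OCc9ccccc9)cc(OCc9ccccc9)c3c2O[C@H](c2ccc(OCc9ccccc9)c(OCc9ccccc9)c2)[C@@H](OC(=O)c2cc(OCc9ccccc9)c(OCc9ccccc9)c(OCc9ccccc9)c2)C3)c2c(OCc9ccccc9)cc(OCc9ccccc9)cc2O[C@@H]1c1cc(OCc9ccccc9)c(OCc9ccccc9)c(OCc9ccccc9)c1)c1cc(OCc9ccccc9)c(OCc9ccccc9)c(OCc9ccccc9)c1
A4 | alternative 2 | open-chain C4 carbinol (either epimer) with the C3 tri-O-benzylgallate, the C2 3,5-bis(benzyloxy)phenyl ether and the tetra-O-benzyl-catechin gallate-8-yl group on C4 | O=C(O[C@H](C(O)c2c(OCc9ccccc9)cc(OCc9ccccc9)c3c2O[C@H](c2ccc(OCc9ccccc9)c(OCc9ccccc9)c2)[C@@H](OC(=O)c2cc(OCc9ccccc9)c(OCc9ccccc9)c(OCc9ccccc9)c2)C3)[C@H](Oc2cc(OCc9ccccc9)cc(OCc9ccccc9)c2)c2cc(OCc9ccccc9)c(OCc9ccccc9)c(OCc9ccccc9)c2)c2cc(OCc9ccccc9)c(OCc9ccccc9)c(OCc9ccccc9)c2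
A5 | alternative 3 | [penta-O-benzyl-3-O-TBS-epigallocatechin]-(4β→8)-[tetra-O-benzyl-3-O-TBS-catechin] | CC(C)(C)[Si](C)(C)O[C@@H]1[C@@H](c2c(OCc9ccccc9)cc(OCc9ccccc9)c3c2O[C@H](c2ccc(OCc9ccccc9)c(OCc9ccccc9)c2)[C@@H](O[Si](C)(C)C(C)(C)C)C3)c2c(OCc9ccccc9)cc(OCc9ccccc9)cc2O[C@@H]1c1cc(OCc9ccccc9)c(OCc9ccccc9)c(OCc9ccccc9)c1
A6 | alternative 3 | open-chain C2 alcohol with the C3 silyl ether and, on C4, the 3-bromo-4,6-bis(benzyloxy)phenyl group and the tetra-O-benzyl-3-O-TBS-catechin-8-yl group | CC(C)(C)[Si](C)(C)O[C@H]([C@@H](c2c(OCc9ccccc9)cc(OCc9ccccc9)c3c2O[C@H](c2ccc(OCc9ccccc9)c(OCc9ccccc9)c2)[C@@H](O[Si](C)(C)C(C)(C)C)C3)c2cc(Br)c(OCc9ccccc9)cc2OCc9ccccc9)[C@H](O)c2cc(OCc9ccccc9)c(OCc9ccccc9)c(OCc9ccccc9)c2
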